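## Retrosynthetic overview

1. Target 34 ← DDQ release of the C8 tertiary hydroxyl and acetylation of O9 ← macrocycle 32 ← SmI2 closure of the ten-membered ring: the ketyl carbon C9 (from aldehyde 31) bonds to the tetronate β-carbon C8, setting C8, C9 and C17.
2. Seco-aldehyde 31 ← boron aldol (C3–C4) of ring A methyl ketone 14 with Z-enal 25, then Evans–Tishchenko reduction with butanal (butyrate on O4, C2 carbinol anti).
3. Ketone 14 ← dianionic Ireland–Claisen (C1–C10), Fráter–Seebach methylation (quaternary C1) and ring-closing metathesis, from chlorohydrin ester 4 and prenol 1.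
4. Enal 25 ← PMB tetronate 19 and acrolein 17 by asymmetric vinylogous Mukaiyama aldol (C7), then rhenium-catalysed 1,3-transposition (5Z alkene, O16).
5. Ring order: lactone (bought as 18) → ring A (metathesis, step 7) → ten-membered ring (SmI2, step 23).

Assumption: the target is taken exactly as the given SMILES, (1R,2R,4R,5Z,7S,8S,9R,10S,14S,17R) in briarane numbering (used for all locants below); the senses of induction of (R)-BINOL/Ti(OiPr)4 (step 14) and (−)-Ipc2BCl (step 18) are taken by analogy with simple substrates, and the antipodal reagent would be used if either proved opposite.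

## Route

### Fragment A (ring A methyl ketone 14)

Step 1
Reactants: 1 3-methylbut-2-en-1-ol (prenol)
Product: 2 tert-butyldimethyl[(3-methylbut-2-en-1-yl)oxy]silane
Conditions: t-BuMe2SiCl, imidazole, CH2Cl2, 0 → 23 °C
Reagents that add atoms: tert-butyldimethylsilyl chloride, CC(C)(C)[Si](C)(C)Cl
Why: routine silylation of a primary alcohol gives an ether that survives the strong bases, metathesis and Lewis acids used up to step 21.

Step 2
Reactants: 2 tert-butyldimethyl[(3-methylbut-2-en-1-yl)oxy]silane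
Product: 3 (2E)-4-[(tert-butyldimethylsilyl)oxy]-2-methylbut-2-en-1-ol
Conditions: SeO2 (0.3 equiv), t-BuOOH (3 equiv), salicylic acid (0.1 equiv), CH2Cl2, 23 °C
Reagents that add atoms: tert-butyl hydroperoxide, CC(C)(C)OO
Why: Riley allylic oxidation (ene reaction then [2,3] shift) hydroxylates only the E-methyl group of a trisubstituted alkene, which fixes the E geometry needed in step 5.

Step 3
Reactants: 4 ethyl (3R)-4-chloro-3-hydroxybutanoate
Product: 6 ethyl (3S)-3-hydroxyhex-5-enoate, via ethyl 2-[(2R)-oxiran-2-yl]acetate 5 (not isolated)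
Conditions: CH2=CHMgBr (3.2 equiv), CuI (0.1 equiv), THF, −40 → −10 °C
Reagents that add atoms: vinylmagnesium bromide, C=C[Mg]Br
Why: the magnesium chloro-alkoxide closes to the epoxide, which the vinyl cuprate opens at the terminal carbon (copper-catalysed Grignard epoxide opening) faster than the ester is attacked at low temperature; the carbinol centre is untouched and only its descriptor changes.

Step 4
Reactants: 6 ethyl (3S)-3-hydroxyhex-5-enoate; 3 (2E)-4-[(tert-butyldimethylsilyl)oxy]-2-methylbut-2-en-1-ol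
Product: 7 (2E)-4-[(tert-butyldimethylsilyl)oxy]-2-methylbut-2-en-1-yl (3S)-3-hydroxyhex-5-enoate
Conditions: Bu2SnO (0.1 equiv), toluene, 110 °C, 4 Å MS (ethanol removed)
Reagents that add atoms: none
Why: neutral tin-catalysed transesterification exchanges the ethyl for the allylic ester without dehydrating the β-hydroxy ester or touching the silyl ether.

Step 5
Reactants: 7 (2E)-4-[(tert-butyldimethylsilyl)oxy]-2-methylbut-2-en-1-yl (3S)-3-hydroxyhex-5-enoate
Product: 9 methyl (2S,3S)-2-[(2R)-1-[(tert-butyldimethylsilyl)oxy]-3-methylbut-3-en-2-yl]-3-hydroxyhex-5-enoate, via Claisen acid 8 (not isolated)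
Conditions: LiN(iPr)2 (2.6 equiv), THF, −78 → 23 °C, 14 h; then AcOH, MeOH, Me3SiCHN2, 0 °C
Reagents that add atoms: (trimethylsilyl)diazomethane, C[Si](C)(C)C=[N+]=[N-]
Why: dianionic Ireland–Claisen rearrangement, in which the lithium-chelated alkoxide enolate (C14 cis to OLi) rearranges through a chair on the face anti to the allyl group of the carbinol, the E alkene placing C9 equatorial, so that C10 is set relative to C14 (C1 is reset in step 6).

Step 6
Reactants: 9 methyl (2S,3S)-2-[(2R)-1-[(tert-butyldimethylsilyl)oxy]-3-methylbut-3-en-2-yl]-3-hydroxyhex-5-enoate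
Product: 10 methyl (2R,3S)-2-[(2S)-1-[(tert-butyldimethylsilyl)oxy]-3-methylbut-3-en-2-yl]-3-hydroxy-2-methylhex-5-enoate
Conditions: LiN(iPr)2 (2.5 equiv), THF, −78 → −20 °C; MeI (3 equiv), DMPU, −78 → −30 °C
Reagents that add atoms: iodomethane, CI
Why: Fráter–Seebach alkylation, in which the chelated dianion (allyl group of C14 pseudo-axial because of the α-substituent) is methylated anti to that group, giving quaternary C1 with the methyl anti to O14 as in the target.

Step 7
Reactants: 10 methyl (2R,3S)-2-[(2S)-1-[(tert-butyldimethylsilyl)oxy]-3-methylbut-3-en-2-yl]-3-hydroxy-2-methylhex-5-enoate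
Product: 11 methyl (1R,2S,6S)-2-{[(tert-butyldimethylsilyl)oxy]methyl}-6-hydroxy-1,3-dimethylcyclohex-3-ene-1-carboxylate
Conditions: second-generation Grubbs catalyst RuCl2(H2IMes)(PCy3)(=CHPh) (5 mol%), CH2Cl2, 40 °C
Reagents that add atoms: none
Why: ring-closing metathesis of the isopropenyl and allyl groups gives the trisubstituted C11=C12 cyclohexene, helped by the adjacent quaternary carbon, without touching any stereocentre.

Step 8
Reactants: 11 methyl (1R,2S,6S)-2-{[(tert-butyldimethylsilyl)oxy]methyl}-6-hydroxy-1,3-dimethylcyclohex-3-ene-1-carboxylate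
Product: 13 1-[(1R,2S,6S)-2-{[(tert-butyldimethylsilyl)oxy]methyl}-6-hydroxy-1,3-dimethylcyclohex-3-en-1-yl]ethan-1-one, via α-trimethylsilyl ketone 12 (not isolated)
Conditions: Me3SiCH2Li (4 equiv), pentane/THF, 0 → 23 °C; then MeOH
Reagents that add atoms: (trimethylsilyl)methyllithium, C[Si](C)(C)C[Li]
Why: nucleophilic acyl substitution of the hindered ester stops at the ketone stage because the α-silyl ketone is deprotonated at once (which also prevents retro-aldol), and methanol then removes the silyl group to leave the methyl ketone.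

Step 9
Reactants: 13 1-[(1R,2S,6S)-2-{[(tert-butyldimethylsilyl)oxy]methyl}-6-hydroxy-1,3-dimethylcyclohex-3-en-1-yl]ethan-1-one
Product: 14 (1S,5S,6R)-6-acetyl-5-{[(tert-butyldimethylsilyl)oxy]methyl}-4,6-dimethylcyclohex-3-en-1-yl acetate (fragment A)
Conditions: Ac2O, DMAP, pyridine, CH2Cl2, 23 °C
Reagents that add atoms: acetic anhydride, CC(=O)OC(C)=O
Why: acetylation installs the final 14-acetate and removes the hydroxyl that would otherwise compete as a directing group in step 19; the quaternary α-carbon makes β-elimination impossible.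

### Fragment B (Z-enal 25)

Step 10
Reactants: 15 2-methylidenepropane-1,3-diol
Product: 16 2-{[(triethylsilyl)oxy]methyl}prop-2-en-1-ol
Conditions: NaH (1.0 equiv), THF, 0 °C; Et3SiCl (1.0 equiv)
Reagents that add atoms: chlorotriethylsilane, CC[Si](Cl)(CC)CC
Why: monosilylation of a symmetrical diol through its sparingly soluble monosodium alkoxide gives mainly the mono-ether.

Step 11
Reactants: 16 2-{[(triethylsilyl)oxy]methyl}prop-2-en-1-ol
Product: 17 2-{[(triethylsilyl)oxy]methyl}prop-2-enal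
Conditions: MnO2 (15 equiv), CH2Cl2, 23 °C
Reagents that add atoms: none
Why: neutral oxidation of an allylic alcohol gives the 2-substituted acrolein without loss of the silyl ether.

Step 12
Reactants: 18 4-hydroxy-3-methylfuran-2(5H)-one (3-methyltetronic acid)
Product: 19 4-[(4-methoxybenzyl)oxy]-3-methylfuran-2(5H)-one
Conditions: 4-MeOC6H4CH2OH, PPh3, DIAD, THF, 0 → 23 °C
Reagents that add atoms: 4-methoxybenzyl alcohol, COc1ccc(CO)cc1
Why: Mitsunobu O-alkylation of the acidic enol gives the tetronate, with the PMB group as the later-removable mask of the C8 oxygen.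

Step 13
Reactants: 19 4-[(4-methoxybenzyl)oxy]-3-methylfuran-2(5H)-one
Product: 20 {[4-[(4-methoxybenzyl)oxy]-3-methylfuran-2-yl]oxy}trimethylsilane
Conditions: Me3SiOTf (1.1 equiv), Et3N (1.3 equiv), Et2O, 0 °C; filtered under argon and used at once
Reagents that add atoms: trimethylsilyl triflate, C[Si](C)(C)OS(=O)(=O)C(F)(F)F
Why: soft enolisation (O-silylation then loss of the C5 proton) gives the 2-silyloxyfuran, the dienolate equivalent that reacts through C5.

Step 14
Reactants: 20 {[4-[(4-methoxybenzyl)oxy]-3-methylfuran-2-yl]oxy}trimethylsilane; 17 2-{[(triethylsilyl)oxy]methyl}prop-2-enal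
Product: 22 (5S)-5-[(1S)-1-hydroxy-2-{[(triethylsilyl)oxy]methyl}prop-2-en-1-yl]-4-[(4-methoxybenzyl)oxy]-3-methylfuran-2(5H)-one, via O-trimethylsilyl aldolate 21 (not isolated)
Conditions: Ti(OiPr)4 (20 mol%), (R)-BINOL (20 mol%), Et2O, −20 °C; then 1 M HCl, THF, 0 °C
Reagents that add atoms: none
Why: catalytic asymmetric vinylogous Mukaiyama aldol, in which the titanium BINOLate activates the aldehyde and the silyloxyfuran attacks through C5 in an open anti-selective transition state, fixing C7 as S (the C6 carbinol centre is erased in step 15).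

Step 15
Reactants: 22 (5S)-5-[(1S)-1-hydroxy-2-{[(triethylsilyl)oxy]methyl}prop-2-en-1-yl]-4-[(4-methoxybenzyl)oxy]-3-methylfuran-2(5H)-one
Product: 23 (5S)-5-[(1Z)-3-hydroxy-2-{[(triethylsilyl)oxy]methyl}prop-1-en-1-yl]-4-[(4-methoxybenzyl)oxy]-3-methylfuran-2(5H)-one
Conditions: Ph3SiOReO3 (3 mol%), Et2O, −50 → −30 °C, 30 min; Et3N quench
Reagents that add atoms: none
Why: rhenium-oxo-catalysed [3,3] 1,3-transposition of the allylic alcohol through its perrhenate ester, whose chair with the furanone substituent equatorial puts C7 trans to the migrating terminus C16 and so cis to C4 (5Z); the trisubstituted alkene and primary alcohol are favoured, and a short cold reaction keeps the kinetic geometry.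

Step 16
Reactants: 23 (5S)-5-[(1Z)-3-hydroxy-2-{[(triethylsilyl)oxy]methyl}prop-1-en-1-yl]-4-[(4-methoxybenzyl)oxy]-3-methylfuran-2(5H)-one
Product: 24 (2Z)-3-[(2S)-3-[(4-methoxybenzyl)oxy]-4-methyl-5-oxo-2,5-dihydrofuran-2-yl]-2-{[(triethylsilyl)oxy]methyl}prop-2-en-1-yl acetate
Conditions: Ac2O, pyridine, DMAP (cat.), CH2Cl2, 0 °C
Reagents that add atoms: acetic anhydride, CC(=O)OC(C)=O
Why: acetylation of the primary allylic alcohol installs the final 16-acetate under conditions too mild to remove the C7 proton.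

Step 17
Reactants: 24 (2Z)-3-[(2S)-3-[(4-methoxybenzyl)oxy]-4-methyl-5-oxo-2,5-dihydrofuran-2-yl]-2-{[(triethylsilyl)oxy]methyl}prop-2-en-1-yl acetate
Product: 25 (2Z)-2-formyl-3-[(2S)-3-[(4-methoxybenzyl)oxy]-4-methyl-5-oxo-2,5-dihydrofuran-2-yl]prop-2-en-1-yl acetate (fragment B)
Conditions: IBX (3 equiv), DMSO, 23 °C; used at once
Reagents that add atoms: none
Why: one-pot oxidative desilylation (cleavage of the primary triethylsilyl ether then IBX oxidation) under neutral conditions avoids base-induced isomerisation of the labile Z-enal and epimerisation at C7.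

### Union and endgame

Step 18
Reactants: 14 (1S,5S,6R)-6-acetyl-5-{[(tert-butyldimethylsilyl)oxy]methyl}-4,6-dimethylcyclohex-3-en-1-yl acetate; 25 (2Z)-2-formyl-3-[(2S)-3-[(4-methoxybenzyl)oxy]-4-methyl-5-oxo-2,5-dihydrofuran-2-yl]prop-2-en-1-yl acetate
Product: 27 β-hydroxy ketone (4R,5Z,7S; C2 ketone; ring A as in 14), via enol diisopinocampheylborinate 26 (not isolated)
Conditions: 14, (−)-Ipc2BCl (1.5 equiv), Et3N (1.7 equiv), Et2O, 0 °C, 2 h; then 25, −78 → −25 °C; then pH 7 buffer, MeOH, 30% H2O2, 0 °C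
Reagents that add atoms: none
Why: Paterson boron aldol, in which the methyl group is the only enolisable ketone position (esters are not enolised by R2BCl/Et3N) and the chiral enol borinate adds 1,2 to the Re face of the enal through a cyclic transition state, setting C4 as R by reagent control.

Step 19
Reactants: 27 β-hydroxy ketone (4R,5Z,7S; C2 ketone)
Product: 28 4-butyrate 2-alcohol (2R,4R,5Z,7S)
Conditions: n-PrCHO (6 equiv), SmI2 (0.3 equiv, premixed with the aldehyde), THF, −10 °C
Reagents that add atoms: butanal, CCCC=O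
Why: Evans–Tishchenko reduction, in which the C4 hydroxyl forms a hemiacetal with butanal on trivalent samarium and delivers its hydride to the C2 ketone through a six-membered chair, giving the 2,4-anti carbinol (2R) and leaving the butyrate on O4 in one operation.

Step 20
Reactants: 28 4-butyrate 2-alcohol (2R,4R,5Z,7S)
Product: 29 2,14,16-triacetate 4-butyrate 9-silyl ether
Conditions: Ac2O, DMAP, pyridine, 40 °C
Reagents that add atoms: acetic anhydride, CC(=O)OC(C)=O
Why: acetylation of the hindered C2 carbinol gives the final 2-acetate and removes the hydroxyl that would form a lactol with the C9 aldehyde.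

Step 21
Reactants: 29 2,14,16-triacetate 4-butyrate 9-silyl ether
Product: 30 seco C9 primary alcohol
Conditions: HF·pyridine, pyridine, THF, 0 → 23 °C
Reagents that add atoms: none
Why: buffered fluoride removes the primary silyl ether without acyl migration, ester cleavage or loss of the C7 proton.

Step 22
Reactants: 30 seco C9 primary alcohol
Product: 31 seco C9 aldehyde
Conditions: Dess–Martin periodinane, NaHCO3, CH2Cl2, 0 °C; used at once
Reagents that add atoms: none
Why: buffered Dess–Martin oxidation gives the β,γ-unsaturated aldehyde without epimerising C10 or moving the C11=C12 alkene into conjugation.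

Step 23
Reactants: 31 seco C9 aldehyde
Product: 32 ten-membered 9-alcohol 8-PMB ether (1R,2R,4R,5Z,7S,8R,9R,10S,14S,17R)
Conditions: SmI2 (3 equiv), t-BuOH (5 equiv), THF, 31 added over 6 h to a final 0.002 M, 0 → 23 °C
Reagents that add atoms: none
Why: Proposed new method: one-electron reduction of the C9 aldehyde gives a nucleophilic samarium ketyl (a carbonyl carbon of reversed polarity) that adds within the molecule to C8, the β-carbon of the tetronate (a vinylogous carbonate and itself an electrophilic carbon), closing the ten-membered ring, after which a second electron gives the C17 samarium enolate that t-BuOH protonates; C8 is expected from attack on the butenolide face anti to the C7 alkenyl group (trans ring fusion), C17 from proton delivery by the samarium-bound alcohol on the C9 side, and C9 from the least-strained transition state in which trivalent samarium bridges the ketyl and C8 ether oxygens; the closest known reactions are SmI2 ketyl additions to β-alkoxyacrylates (Nakata cyclic ether synthesis) and SmI2 ketyl–olefin closures of medium rings, whereas a ten-membered closure onto a tetrasubstituted tetronate has no precedent.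

Step 24
Reactants: 32 ten-membered 9-alcohol 8-PMB ether
Product: 33 9-acetate 8-PMB ether
Conditions: Ac2O, DMAP, pyridine, 0 → 23 °C
Reagents that add atoms: acetic anhydride, CC(=O)OC(C)=O
Why: acetylation of the only free (secondary) hydroxyl gives the 9-acetate while the tertiary C8 oxygen is still masked.

Step 25
Reactants: 33 9-acetate 8-PMB ether
Product: 34 CNP0290502.1
Conditions: DDQ (2 equiv), CH2Cl2/pH 7 buffer (10:1), 0 → 23 °C
Reagents that add atoms: none
Why: oxidative cleavage of the PMB ether (hydride abstraction then hydrolysis of the oxocarbenium ion) frees the tertiary C8 hydroxyl under neutral conditions that leave the five esters and both trisubstituted alkenes untouched.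

## Compound list

1 | 3-methylbut-2-en-1-ol (prenol) | CC(C)=CCO | starting material
2 | tert-butyldimethyl[(3-methylbut-2-en-1-yl)oxy]silane | CC(C)=CCO[Si](C)(C)C(C)(C)C | intermediate
3 | (2E)-4-[(tert-butyldimethylsilyl)oxy]-2-methylbut-2-en-1-ol | OC/C(C)=C/CO[Si](C)(C)C(C)(C)C | intermediate
4 | ethyl (3R)-4-chloro-3-hydroxybutanoate | CCOC(=O)C[C@@H](O)CCl | starting material
5 | ethyl 2-[(2R)-oxiran-2-yl]acetate (not isolated) | CCOC(=O)C[C@@H]1CO1 | intermediate
6 | ethyl (3S)-3-hydroxyhex-5-enoate | CCOC(=O)C[C@@H](O)CC=C | intermediate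
7 | (2E)-4-[(tert-butyldimethylsilyl)oxy]-2-methylbut-2-en-1-yl (3S)-3-hydroxyhex-5-enoate | O=C(C[C@@H](O)CC=C)OC/C(C)=C/CO[Si](C)(C)C(C)(C)C | intermediate
8 | (2S,3S)-2-[(2R)-1-[(tert-butyldimethylsilyl)oxy]-3-methylbut-3-en-2-yl]-3-hydroxyhex-5-enoic acid (Claisen acid, not isolated) | OC(=O)[C@H]([C@@H](O)CC=C)[C@@H](CO[Si](C)(C)C(C)(C)C)C(C)=C | intermediate
9 | methyl (2S,3S)-2-[(2R)-1-[(tert-butyldimethylsilyl)oxy]-3-methylbut-3-en-2-yl]-3-hydroxyhex-5-enoate | COC(=O)[C@H]([C@@H](O)CC=C)[C@@H](CO[Si](C)(C)C(C)(C)C)C(C)=C | intermediate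
10 | methyl (2R,3S)-2-[(2S)-1-[(tert-butyldimethylsilyl)oxy]-3-methylbut-3-en-2-yl]-3-hydroxy-2-methylhex-5-enoate | COC(=O)[C@@](C)([C@@H](O)CC=C)[C@@H](CO[Si](C)(C)C(C)(C)C)C(C)=C | intermediate
11 | methyl (1R,2S,6S)-2-{[(tert-butyldimethylsilyl)oxy]methyl}-6-hydroxy-1,3-dimethylcyclohex-3-ene-1-carboxylate | COC(=O)[C@@]1(C)[C@@H](O)CC=C(C)[C@@H]1CO[Si](C)(C)C(C)(C)C | intermediate
12 | 1-[(1R,2S,6S)-2-{[(tert-butyldimethylsilyl)oxy]methyl}-6-hydroxy-1,3-dimethylcyclohex-3-en-1-yl]-2-(trimethylsilyl)ethan-1-one (not isolated) | C[Si](C)(C)CC(=O)[C@@]1(C)[C@@H](O)CC=C(C)[C@@H]1CO[Si](C)(C)C(C)(C)C | intermediate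
13 | 1-[(1R,2S,6S)-2-{[(tert-butyldimethylsilyl)oxy]methyl}-6-hydroxy-1,3-dimethylcyclohex-3-en-1-yl]ethan-1-one | CC(=O)[C@@]1(C)[C@@H](O)CC=C(C)[C@@H]1CO[Si](C)(C)C(C)(C)C | intermediate
14 | (1S,5S,6R)-6-acetyl-5-{[(tert-butyldimethylsilyl)oxy]methyl}-4,6-dimethylcyclohex-3-en-1-yl acetate (fragment A) | CC(=O)[C@@]1(C)[C@@H](OC(C)=O)CC=C(C)[C@@H]1CO[Si](C)(C)C(C)(C)C | intermediate
15 | 2-methylidenepropane-1,3-diol | C=C(CO)CO | starting material
16 | 2-{[(triethylsilyl)oxy]methyl}prop-2-en-1-ol | C=C(CO)CO[Si](CC)(CC)CC | intermediate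
17 | 2-{[(triethylsilyl)oxy]methyl}prop-2-enal | C=C(C=O)CO[Si](CC)(CC)CC | intermediate
18 | 4-hydroxy-3-methylfuran-2(5H)-one (3-methyltetronic acid) | CC1=C(O)COC1=O | starting material
19 | 4-[(4-methoxybenzyl)oxy]-3-methylfuran-2(5H)-one | CC1=C(OCc2ccc(OC)cc2)COC1=O | intermediate
20 | {[4-[(4-methoxybenzyl)oxy]-3-methylfuran-2-yl]oxy}trimethylsilane | COc1ccc(COc2coc(O[Si](C)(C)C)c2C)cc1 | intermediate
21 | O-trimethylsilyl ether of 22 (not isolated) | CC1=C(OCc2ccc(OC)cc2)[C@H]([C@@H](O[Si](C)(C)C)C(=C)CO[Si](CC)(CC)CC)OC1=O | intermediate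
22 | (5S)-5-[(1S)-1-hydroxy-2-{[(triethylsilyl)oxy]methyl}prop-2-en-1-yl]-4-[(4-methoxybenzyl)oxy]-3-methylfuran-2(5H)-one | CC1=C(OCc2ccc(OC)cc2)[C@H]([C@@H](O)C(=C)CO[Si](CC)(CC)CC)OC1=O | intermediate
23 | (5S)-5-[(1Z)-3-hydroxy-2-{[(triethylsilyl)oxy]methyl}prop-1-en-1-yl]-4-[(4-methoxybenzyl)oxy]-3-methylfuran-2(5H)-one | CC1=C(OCc2ccc(OC)cc2)[C@H](/C=C(\CO[Si](CC)(CC)CC)CO)OC1=O | intermediate
24 | (2Z)-3-[(2S)-3-[(4-methoxybenzyl)oxy]-4-methyl-5-oxo-2,5-dihydrofuran-2-yl]-2-{[(triethylsilyl)oxy]methyl}prop-2-en-1-yl acetate | CC1=C(OCc2ccc(OC)cc2)[C@H](/C=C(\CO[Si](CC)(CC)CC)COC(C)=O)OC1=O | intermediate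
25 | (2Z)-2-formyl-3-[(2S)-3-[(4-methoxybenzyl)oxy]-4-methyl-5-oxo-2,5-dihydrofuran-2-yl]prop-2-en-1-yl acetate (fragment B) | CC1=C(OCc2ccc(OC)cc2)[C@H](/C=C(\C=O)COC(C)=O)OC1=O | intermediate
26 | enol bis[(−)-isopinocampheyl]borinate of 14 (not isolated) | C=C(OB([C@@H]2C[C@@H]3C[C@H]([C@H]2C)C3(C)C)[C@@H]2C[C@@H]3C[C@H]([C@H]2C)C3(C)C)[C@@]1(C)[C@@H](OC(C)=O)CC=C(C)[C@@H]1CO[Si](C)(C)C(C)(C)C | intermediate
27 | β-hydroxy ketone: C2 ketone, (4R)-alcohol, 5Z, 7S, 14- and 16-acetates, 9-O-TBS, 8-O-PMB tetronate | O[C@@H](/C(COC(C)=O)=C\[C@@H]1OC(=O)C(C)=C1OCc1ccc(OC)cc1)CC(=O)[C@@]1(C)[C@@H](OC(C)=O)CC=C(C)[C@@H]1CO[Si](C)(C)C(C)(C)C | intermediate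
28 | (2R)-alcohol (4R)-butyrate, otherwise as 27 | CCCC(=O)O[C@@H](/C(COC(C)=O)=C\[C@@H]1OC(=O)C(C)=C1OCc1ccc(OC)cc1)C[C@@H](O)[C@@]1(C)[C@@H](OC(C)=O)CC=C(C)[C@@H]1CO[Si](C)(C)C(C)(C)C | intermediate
29 | 2,14,16-triacetate 4-butyrate 9-O-TBS seco compound | CCCC(=O)O[C@@H](/C(COC(C)=O)=C\[C@@H]1OC(=O)C(C)=C1OCc1ccc(OC)cc1)C[C@@H](OC(C)=O)[C@@]1(C)[C@@H](OC(C)=O)CC=C(C)[C@@H]1CO[Si](C)(C)C(C)(C)C | intermediate
30 | seco C9 primary alcohol | CCCC(=O)O[C@@H](/C(COC(C)=O)=C\[C@@H]1OC(=O)C(C)=C1OCc1ccc(OC)cc1)C[C@@H](OC(C)=O)[C@@]1(C)[C@@H](OC(C)=O)CC=C(C)[C@@H]1CO | intermediate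
31 | seco C9 aldehyde | CCCC(=O)O[C@@H](/C(COC(C)=O)=C\[C@@H]1OC(=O)C(C)=C1OCc1ccc(OC)cc1)C[C@@H](OC(C)=O)[C@@]1(C)[C@@H](OC(C)=O)CC=C(C)[C@@H]1C=O | intermediate
32 | macrocycle: (9R)-alcohol, 8-O-PMB ether, 17R, 2,14,16-triacetate 4-butyrate | CCCC(=O)O[C@@H]1C[C@@H](OC(C)=O)[C@@]2(C)[C@@H](OC(C)=O)CC=C(C)[C@@H]2[C@@H](O)[C@@]2(OCc3ccc(OC)cc3)[C@H](/C=C\1COC(C)=O)OC(=O)[C@@H]2C | intermediate
33 | macrocycle: 2,9,14,16-tetraacetate 4-butyrate 8-O-PMB ether | CCCC(=O)O[C@@H]1C[C@@H](OC(C)=O)[C@@]2(C)[C@@H](OC(C)=O)CC=C(C)[C@@H]2[C@@H](OC(C)=O)[C@@]2(OCc3ccc(OC)cc3)[C@H](/C=C\1COC(C)=O)OC(=O)[C@@H]2C | intermediate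
34 | CNP0290502.1 | CCCC(=O)O[C@@H]1C[C@@H](OC(C)=O)[C@@]2(C)[C@@H](OC(C)=O)CC=C(C)[C@@H]2[C@@H](OC(C)=O)[C@@]2(O)[C@H](/C=C\1COC(C)=O)OC(=O)[C@@H]2C | target

## Summary

Total step count: 25 (fragment A 9, fragment B 8, union and endgame 8).
Longest linear sequence: 16 steps (steps 1, 2, 4–9, 18–25).

Three steps most likely to fail:

Step 23 (ten-membered SmI2 closure). The foreseeable failures are simple reduction of the ketyl before it cyclises, loss of the C8 alkoxide from the samarium enolate, or the wrong C9 epimer. The fallback sets out from 31 and returns at 32. The aldehyde is treated with PhSeSiMe3 and catalytic ZnI2 in CH2Cl2 to give the O-trimethylsilyl hemiselenoacetal F1 (both C9 epimers). The α-silyloxy alkyl radical, the same reversed-polarity C9 synthon but now neutral and chain-carried, is released from it with (Me3Si)3SiH and AIBN in benzene at 80 °C under syringe-pump dilution. Addition to C8 and hydrogen-atom transfer to C17 give the 9-O-trimethylsilyl macrocycle F2; no metal enolate is formed, so β-alkoxide loss and over-reduction cannot occur. Citric acid in MeOH then gives 32.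

Step 14 (asymmetric vinylogous aldol). Enantio- and anti-selectivity are untested for a 4-alkoxy-3-methyl silyloxyfuran.

Step 15 (1,3-transposition). The 5Z geometry rests on kinetic chair control and could erode by re-equilibration. The fallback sets out from 23, taken as whatever E/Z mixture step 15 delivers, and returns at 25. AcOH/THF/H2O removes the triethylsilyl group to give the diol F3, whose two hydroxymethyl arms are identical, so the geometric problem disappears. Lipase-catalysed monoacetylation (Amano lipase PS, vinyl acetate, t-BuOMe) acylates the more exposed arm, trans to the lactone carbon, to give the monoacetate F4. Dess–Martin oxidation of the remaining cis arm gives 25.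

Further compounds
F1 | step 23 | O-trimethylsilyl hemiselenoacetal of 31 (C9 epimers) | CCCC(=O)O[C@@H](/C(COC(C)=O)=C\[C@@H]1OC(=O)C(C)=C1OCc1ccc(OC)cc1)C[C@@H](OC(C)=O)[C@@]1(C)[C@@H](OC(C)=O)CC=C(C)[C@@H]1C(O[Si](C)(C)C)[Se]c1ccccc1
F2 | step 23 | 9-O-trimethylsilyl ether of 32 | CCCC(=O)O[C@@H]1C[C@@H](OC(C)=O)[C@@]2(C)[C@@H](OC(C)=O)CC=C(C)[C@@H]2[C@@H](O[Si](C)(C)C)[C@@]2(OCc3ccc(OC)cc3)[C@H](/C=C\1COC(C)=O)OC(=O)[C@@H]2C
F3 | step 15 | (5S)-5-[3-hydroxy-2-(hydroxymethyl)prop-1-en-1-yl]-4-[(4-methoxybenzyl)oxy]-3-methylfuran-2(5H)-one | CC1=C(OCc2ccc(OC)cc2)[C@H](C=C(CO)CO)OC1=O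
F4 | step 15 | (2E)-2-(hydroxymethyl)-3-[(2S)-3-[(4-methoxybenzyl)oxy]-4-methyl-5-oxo-2,5-dihydrofuran-2-yl]prop-2-en-1-yl acetate | CC1=C(OCc2ccc(OC)cc2)[C@H](/C=C(\CO)COC(C)=O)OC1=O
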